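**Assumption:** the target is taken exactly as drawn, (1S,4aS,6S,7R,7aS); atoms are labelled with iridoid numbering (C1, O2, C3, C4, C5, C6, C7, C8, C9, C10 = CH2OAc carbon, C11 = C4–CH2O carbon). This is a paper route; nothing here has been run.

## Retrosynthetic overview

1. Target ⇐ selective C11–OH isovaleroylation ⇐ Luche reduction of the C11 aldehyde ⇐ trans-diol monoacetate 12.
2. 12 ⇐ acetate-assisted opening of the convex-face 7,8-epoxide 11 with inversion at C8 ⇐ ene/oxygen-transfer on the 8(10)-methylene bicycle 9.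
3. Key step: the cyclopentane (second ring) is closed by 5-exo-dig cyclization of the C9 radical of a 1-O-isovaleryl-2-iodopyranoside onto the butynyl arm on C5 (C8–C9 bond, cis ring fusion).
4. Radical precursor 8 ⇐ iodo-acyloxylation of 4H-pyran 6 ⇐ Vilsmeier formylation and EtOH loss from hetero-Diels–Alder adduct 4.
5. The pyran (first ring) comes from a catalytic enantioselective inverse-demand hetero-Diels–Alder of (E)-hept-2-en-6-ynal with ethyl vinyl ether, which sets C5.

## Route

**Step 1**
Reactants: 1, pent-4-ynal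
Product: 2, (2E)-hept-2-en-6-ynal
Conditions: Ph3P=CHCHO (1.05 equiv), PhMe, 80 °C
Reagents that add atoms: (triphenylphosphoranylidene)acetaldehyde, O=CC=P(c1ccccc1)(c1ccccc1)c1ccccc1
Why: Wittig olefination with a stabilized formylmethylene ylide gives the (E)-enal; no stereocentre is formed.

**Step 2**
Reactants: 2, (2E)-hept-2-en-6-ynal; 3, ethyl vinyl ether
Product: 4, (2S,4S)-4-(but-3-yn-1-yl)-2-ethoxy-3,4-dihydro-2H-pyran
Conditions: Jacobsen tridentate Schiff-base Cr(III)Cl catalyst (aminoindanol-derived, 5 mol %; the enantiomer that gives the 4S adduct), 4 Å MS, neat 3, rt, 48 h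
Reagents that add atoms: ethyl vinyl ether, C=COCC
Why: Catalytic enantioselective inverse-electron-demand hetero-Diels–Alder (endo); the catalyst sets pyran C4 (future C5) as S, and the acetal centre is cis but is destroyed in step 4.

**Step 3**
Reactants: 4
Product: 5, (2S,4S)-4-(but-3-yn-1-yl)-2-ethoxy-3,4-dihydro-2H-pyran-5-carbaldehyde
Conditions: preformed POCl3/DMF (1.2 equiv), pyridine, CH2Cl2, −20 → 0 °C; then aq. NaOAc
Reagents that add atoms: N,N-dimethylformamide, CN(C)C=O; water, O
Why: Vilsmeier–Haack formylation at the β-carbon of the enol ether installs C11; it also turns the C3=C4 enol ether into an oxidation-resistant vinylogous formate and differentiates the two halves of the ring before step 4.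

**Step 4**
Reactants: 5
Product: 6, (4S)-4-(but-3-yn-1-yl)-4H-pyran-3-carbaldehyde
Conditions: TMSOTf (1.2 equiv), i-Pr2NEt (1.5 equiv), CH2Cl2, −40 → 0 °C; used directly
Reagents that add atoms: none
Why: Gassman-type acetal-to-enol-ether elimination of EtOH creates the electron-rich C1=C9 enol ether; C5 is untouched and stays stereogenic because the other enol ether already carries CHO.

**Step 5**
Reactants: 6; 7, 3-methylbutanoic (isovaleric) acid
Product: 8, (2S,3R,4R)-4-(but-3-yn-1-yl)-5-formyl-3-iodo-3,4-dihydro-2H-pyran-2-yl 3-methylbutanoate (major trans-diaxial adduct)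
Conditions: NIS (1.1 equiv), 7 (3 equiv), CH2Cl2–MeCN, −30 → 0 °C, dark
Reagents that add atoms: N-iodosuccinimide, O=C1CCC(=O)N1I; isovaleric acid, CC(C)CC(=O)O
Why: Glycal-type iodo-acyloxylation; I+ adds to the β-carbon (C9) of the more electron-rich enol ether and the carboxylate adds axially at C1 (trans-diaxial), installing the C1 isovalerate. The C9 configuration is immaterial because it becomes a radical; if C1 forms as a mixture it should equilibrate to the natural epimer (genipin-type preference).

**Step 6 (key step)**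
Reactants: 8
Product: 9, (1S,4aS,7aS)-4-formyl-7-methylidene-1,4a,5,6,7,7a-hexahydrocyclopenta[c]pyran-1-yl 3-methylbutanoate
Conditions: (TMS)3SiH (1.3 equiv, syringe pump), AIBN (0.2 equiv), PhMe, 80 °C, 0.01 M
Reagents that add atoms: none
Why: 5-exo-dig cyclization of the C9 radical (2-halo-acetal / glycosyl C2-radical type) onto the alkyne forms the C8–C9 bond. The arm on C5 can only reach C9 from its own face, so the ring fusion is cis (H5 and H9 cis) and C9 is set as S. β-Acyloxy radical fragmentation or 1,2-shift is slow compared with cyclization.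

**Step 7**
Reactants: 9
Product: 10, (1S,4aS,6S,7S,7aS)-6,7-epoxy-4-formyl-7-(hydroxymethyl)-1,4a,5,6,7,7a-hexahydrocyclopenta[c]pyran-1-yl 3-methylbutanoate (7β,8β-epoxide, iridoid numbering)
Conditions: O2, TPP (cat.), hν, Ti(OiPr)4, CH2Cl2, −10 °C
Reagents that add atoms: oxygen, O=O
Why: Schenck ene reaction (O at C10, H taken from the C7 methylene) gives the 7-ene-10-hydroperoxide, and Ti(IV)-mediated oxygen transfer (Adam hydroxy-epoxidation) epoxidizes the allylic alkene from the convex face, cis to H5/H9. The deactivated vinylogous formate is inert.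

**Step 8**
Reactants: 10
Product: 11, the 10-O-acetate of 10
Conditions: Ac2O, pyridine, DMAP (cat.), CH2Cl2, 0 °C
Reagents that add atoms: acetic anhydride, CC(=O)OC(C)=O
Why: Standard acetylation of the only free hydroxyl.

**Step 9**
Reactants: 11
Product: 12, (1S,4aS,6S,7R,7aS)-7-(acetoxymethyl)-4-formyl-6,7-dihydroxy-1,4a,5,6,7,7a-hexahydrocyclopenta[c]pyran-1-yl 3-methylbutanoate
Conditions: BF3·OEt2 (1.1 equiv), CH2Cl2, −78 → −40 °C; then H2O/NaHCO3; brief Et3N to bring the acetate onto the primary oxygen
Reagents that add atoms: water, O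
Why: Neighbouring-group participation: the C10 acetate carbonyl opens the epoxide at the tertiary C8 with inversion (5-membered acetoxonium), and hydrolysis gives the trans-diol monoacetate. C7–OH keeps the convex-face configuration and C8–OH ends on the concave face (7S,8R in iridoid numbering = 6S,7R as named).

**Step 10**
Reactants: 12
Product: 13, (1S,4aS,6S,7R,7aS)-7-(acetoxymethyl)-6,7-dihydroxy-4-(hydroxymethyl)-1,4a,5,6,7,7a-hexahydrocyclopenta[c]pyran-1-yl 3-methylbutanoate
Conditions: NaBH4, CeCl3·7H2O, MeOH–THF, −78 °C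
Reagents that add atoms: none
Why: Luche 1,2-reduction of the β-alkoxy enal; esters and the acyl acetal survive at −78 °C.

**Step 11**
Reactants: 13; 14, 3-methylbutanoyl (isovaleryl) chloride
Product: 15, target (CID 42638123)
Conditions: 14 (1.05 equiv), 2,4,6-collidine, CH2Cl2, −78 → −30 °C
Reagents that add atoms: isovaleryl chloride, CC(C)CC(=O)Cl
Why: Chemoselective acylation of the primary allylic C11–OH over the hindered secondary C7–OH and tertiary C8–OH.

## Compound list

1 | pent-4-ynal | C#CCCC=O | starting material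
2 | (2E)-hept-2-en-6-ynal | C#CCC/C=C/C=O | intermediate
3 | ethyl vinyl ether | C=COCC | starting material
4 | (2S,4S)-4-(but-3-yn-1-yl)-2-ethoxy-3,4-dihydro-2H-pyran | CCO[C@@H]1C[C@H](CCC#C)C=CO1 | intermediate
5 | (2S,4S)-4-(but-3-yn-1-yl)-2-ethoxy-3,4-dihydro-2H-pyran-5-carbaldehyde | CCO[C@@H]1C[C@H](CCC#C)C(C=O)=CO1 | intermediate
6 | (4S)-4-(but-3-yn-1-yl)-4H-pyran-3-carbaldehyde | O=CC1=COC=C[C@@H]1CCC#C | intermediate
7 | 3-methylbutanoic acid | CC(C)CC(=O)O | starting material
8 | (2S,3R,4R)-4-(but-3-yn-1-yl)-5-formyl-3-iodo-3,4-dihydro-2H-pyran-2-yl 3-methylbutanoate | CC(C)CC(=O)O[C@@H]1OC=C(C=O)[C@@H](CCC#C)[C@H]1I | intermediate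
9 | (1S,4aS,7aS)-4-formyl-7-methylidene-1,4a,5,6,7,7a-hexahydrocyclopenta[c]pyran-1-yl 3-methylbutanoate | C=C1[C@H]2[C@H](OC(=O)CC(C)C)OC=C(C=O)[C@H]2CC1 | intermediate
10 | (1S,4aS,6S,7S,7aS)-6,7-epoxy-4-formyl-7-(hydroxymethyl)-hexahydrocyclopenta[c]pyran-1-yl 3-methylbutanoate | OC[C@]12O[C@H]1C[C@@H]1C(C=O)=CO[C@@H](OC(=O)CC(C)C)[C@@H]12 | intermediate
11 | 10-O-acetate of 10 | CC(=O)OC[C@]12O[C@H]1C[C@@H]1C(C=O)=CO[C@@H](OC(=O)CC(C)C)[C@@H]12 | intermediate
12 | (1S,4aS,6S,7R,7aS)-7-(acetoxymethyl)-4-formyl-6,7-dihydroxy-hexahydrocyclopenta[c]pyran-1-yl 3-methylbutanoate | CC(=O)OC[C@]1(O)[C@H]2[C@H](OC(=O)CC(C)C)OC=C(C=O)[C@H]2C[C@@H]1O | intermediate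
13 | (1S,4aS,6S,7R,7aS)-7-(acetoxymethyl)-6,7-dihydroxy-4-(hydroxymethyl)-hexahydrocyclopenta[c]pyran-1-yl 3-methylbutanoate | CC(=O)OC[C@]1(O)[C@H]2[C@H](OC(=O)CC(C)C)OC=C(CO)[C@H]2C[C@@H]1O | intermediate
14 | 3-methylbutanoyl chloride | CC(C)CC(=O)Cl | starting material
15 | (1S,4aS,6S,7R,7aS)-7-(acetoxymethyl)-6,7-dihydroxy-4-[(3-methylbutanoyloxy)methyl]-1,4a,5,6,7,7a-hexahydrocyclopenta[c]pyran-1-yl 3-methylbutanoate | CC(=O)OC[C@]1(O)[C@H]2[C@H](OC(=O)CC(C)C)OC=C(COC(=O)CC(C)C)[C@H]2C[C@@H]1O | target

## Summary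

Total steps: 11. Longest linear sequence: 11 (fully linear from pent-4-ynal).

Three steps most likely to fail, each with a fallback that changes the approach:

1. **Step 7 (ene/oxygen transfer).** The 1,1-disubstituted alkene reacts slowly with singlet oxygen, and H-abstraction at C9 instead of C7 would give the wrong alkene. Fallback: carry the C7 oxygen in the side chain as a propargylic acetate, cyclize as in step 6, move the acetate to C10 by Pd(II)-catalysed 1,3-allylic transposition (giving the 7-ene), then epoxidize with mCPBA from the convex face.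
2. **Steps 4–5 (labile 4H-pyran; regio- and anomer control in the iodo-acyloxylation).** Fallback: avoid the 4H-pyran by hydrolysing acetal 5 to the lactol, putting a phenylselenide on C9 by enamine-catalysed α-selenenylation of the open-chain aldehyde, acylating the anomeric OH with 14, and generating the C9 radical from the C–Se bond.
3. **Step 9 (epoxide opening).** Risks are Meinwald rearrangement, attack at C7, or hydrolysis of the vinylogous formate. Fallback: drop the inversion logic; hydroxylate 9 at C7 with SeO2 (retaining the 8(10)-alkene), silylate, dihydroxylate the exocyclic alkene with OsO4 anti to the 7-O-silyl group, then acetylate the primary C10–OH and desilylate.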